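## Structural features

The target is a 7-oxabicyclo[4.1.0]hept-4-ene: a cyclohexene ring (C1–C6) with an oxirane fused across C1–C6, so that the oxirane and C4=C5 together form a vinyl epoxide. C1 is quaternary (oxirane O, C2, C6 and the exocyclic C7H2 that carries a benzoate), C2 bears a free hydroxyl and C3 an allylic benzoate. The four stereocentres C6–C1–C2–C3 are contiguous, with the oxirane oxygen, O2 and O3 all on one face of the ring and C7 on the other. Fragile points are the vinyl epoxide (acid, allylic substitution, zerovalent palladium), the allylic benzoate, and the cis hydroxy/benzoate pair (1,2-acyl migration under base). In addition, every diene intermediate is only one elimination away from an arene. The oxirane is not the real problem, because a cis hydroxyl at C2 can direct an epoxidation of C1=C6. The real problem is the cis-diol pair C2/C3 in absolute form, next to the C7-bearing carbon, with O2 and O3 differentiated. The key step exploits this feature: without the oxirane oxygen the ring is a cyclohexa-1,3-diene (C1=C6–C5=C4) with a cis-diol at C2/C3 and C7 on the diene terminus C1; C1, C6, C5, C4 and C7 map onto C3, C4, C5, C6 and the ester carbon of a 2-pyrone-3-carboxylate, and C2/C3 onto the two carbons of a cis-enediol ether, so that only CO2 has to leave.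

## Logic of the disconnections

**10 ⇒ 9.** The two C–O bonds of the oxirane (C1–O, C6–O) are cut. The cis hydroxyl at C2 is allylic to C1=C6 and can deliver the oxygen to its own face, so both remaining stereocentres follow from C2. The gain is the removal of two stereocentres and of the most labile group until the last step. The forward step must select the trisubstituted C1=C6 over C4=C5 and must not open the vinyl epoxide.

**9 ⇒ 7 (through 8).** The two acyl C–O bonds of the benzoates (at O7 and O3) are cut. This reduces the problem to a triol whose three hydroxyls differ sterically (primary; secondary distal to C1; secondary next to C1). The forward step must leave O2 free and avoid acyl migration.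

**7 ⇒ 5 (through 6).** C7 is taken back from the alcohol to the ester oxidation level (C7–H bonds cut). The ester is what makes the ring-forming step possible and what protects the diene diol against acid. The forward reduction must be 1,2-selective and non-acidic in work-up.

**5 ⇒ 4.** The two C–O bonds of an isopropylidene acetal are added on O2/O3. This ties the diol to the cyclic enediol ether needed for the cycloaddition. The forward hydrolysis must not aromatise the diene.

**4 ⇒ 3.** A CO2 bridge is added across C1 and C4 (C1–C(=O) and C4–O bonds). This converts the labile diene into a bridged lactone that is the direct product of a cycloaddition. The forward step is a thermal cycloreversion that must outrun dimerisation.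

**3 ⇒ 1 + 2.** The bonds C1–C2 and C3–C4 of the carbocycle are cut. This is the key disconnection: the whole ring, the cis relationship at C2/C3 and their absolute configuration come from two achiral, flat heterocycles. The forward step must control the face of 1 and the endo mode; there is no regiochemical demand because 2 is symmetric.

## Other disconnections considered

Alternative 1: cut the C2–O and C3–O bonds on the arene, i.e. enzymatic dearomatising cis-dihydroxylation. This is the first plan that comes to mind.
- Benzyl benzoate itself is a poor substrate for whole-cell toluene dioxygenase oxidation (two arene rings, and an ester that cell esterases are expected to cleave).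
- The practical form therefore starts from the fermentation product (1S,2S)-3-bromocyclohexa-3,5-diene-1,2-diol A1, which has the right configuration. Its acetonide A2 would be methoxycarbonylated with Pd(PPh3)4, CO and MeOH to reach 4.
- That is two steps to 4, the same count as the chosen plan. It depends on a cold-chain biotransformation product available in one enantiomeric series only, and on a carbonylation of a bromodiene that is expected to dimerise readily.
- The chosen plan has C7 in place from the start and reaches either antipode by choice of ligand.

Alternative 2: cut C4=C5, i.e. ring-closing metathesis of the triene A3 with second-generation Grubbs catalyst to the silyl-protected diene acetonide A4.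
- The metathesis is plausible, but it sets no stereocentre.
- A3 needs an erythro diol from a pentose (or from a poorly selective dihydroxylation of a cis-alkene) and a stereodefined (Z)-trisubstituted diene. This is estimated at eight to ten steps before the ring exists, against one step in the chosen plan.

Alternative 3: cut the oxirane last-formed bonds first in the synthetic direction: Birch reduction of benzyl alcohol to A5, then Sharpless asymmetric epoxidation to A6, which fixes C1 and C6 at once.
- In A6 the remaining alkene is C3=C4 and C2 is an unactivated methylene, so an alkene transposition is needed.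
- The cis-diol would then have to be placed on the same face as the existing oxirane, the face that osmylation avoids.
- The chosen plan reverses the order so that O2 directs the oxirane.

Key step: step 1

**Assumptions.** 1 and 2 are taken as purchased. In step 1 the two partners are combined in equimolar amounts, so the cycloaddition is a plain 1:1 addition in which every atom of 1 and 2 ends in 3. The (S,S) ligand is written for step 1; the sense of induction is to be confirmed on the first run and the (R,R) ligand used if the antipode of 3 forms. Target numbering (C1–C7) is used in the discussion of all intermediates.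

## Route

Step 1
Reactants: 1 methyl 2-oxo-2H-pyran-3-carboxylate; 2 2,2-dimethyl-1,3-dioxole
Product: 3 methyl (1R,4S,7S,8R)-7,8-(isopropylidenedioxy)-3-oxo-2-oxabicyclo[2.2.2]oct-5-ene-4-carboxylate (endo adduct; dioxolane oxygens syn to the C5=C6 bridge)
Conditions: Cu(OTf)2 (10 mol %), (S,S)-t-Bu-box [2,2′-(propane-2,2-diyl)bis((4S)-4-tert-butyl-4,5-dihydrooxazole)] (11 mol %), 4 Å MS, CH2Cl2, −20 °C
Reagents that add atoms: none
Why: Inverse-electron-demand Diels–Alder reaction, a known reaction type for 3-alkoxycarbonyl-2-pyrones and enol ethers under chiral copper–bisoxazoline catalysis: 1 chelates the divalent copper centre through its lactone and ester carbonyl oxygens, which lowers the diene LUMO and holds the pyrone in the chiral pocket, while the electron-rich 2 supplies the HOMO. Bonding starts at C6 of the pyrone (the vinylogous acceptor terminus) and ends at C3, so the addition is concerted but asynchronous; if it became stepwise, the second bond would form by 6-(enolexo)-exo-trig attack of the copper enolate on the dioxolanyl oxocarbenium ion with the same outcome. The one ring closed is the carbocycle of the target (bonds C1–C2 and C3–C4 in target numbering), by intermolecular [4+2] addition, suprafacial on both partners. C7 and C8 of 3 (target C3 and C2) are cis because 2 is a ring-locked cis-alkene, and they lie syn to the C5=C6 bridge through the endo transition state usual for enol ethers with this diene. Their absolute configuration, and that of the bridgeheads C1 and C4, comes from the tert-butyl group of the ligand blocking one face of the chelated pyrone. No regiochemical question arises because 2 is symmetric. The step needs both facial and endo selectivity, because an exo adduct of the same facial sense would end as the antipodal diene after loss of CO2.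

Step 2
Reactants: 3 methyl (1R,4S,7S,8R)-7,8-(isopropylidenedioxy)-3-oxo-2-oxabicyclo[2.2.2]oct-5-ene-4-carboxylate
Product: 4 methyl (3aR,7aS)-2,2-dimethyl-3a,7a-dihydro-1,3-benzodioxole-4-carboxylate
Conditions: PhMe (0.02 M), 110 °C
Reagents that add atoms: none
Why: Retro-Diels–Alder extrusion of CO2 from the 2-oxabicyclo[2.2.2]oct-5-en-3-one, driven by gas loss and by conjugation of the new diene with the ester; the bridgehead stereocentres vanish, C3a and C7a are untouched, and high dilution suppresses Diels–Alder dimerisation of 4.

Step 3
Reactants: 4 methyl (3aR,7aS)-2,2-dimethyl-3a,7a-dihydro-1,3-benzodioxole-4-carboxylate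
Product: 5 methyl (5S,6R)-5,6-dihydroxycyclohexa-1,3-diene-1-carboxylate
Conditions: AcOH–H2O (4:1), 35 °C
Reagents that add atoms: none
Why: Acid-catalysed acetal hydrolysis; the diene diol should survive because dehydration to a phenol passes through a cyclohexadienyl cation that the conjugated ester destabilises, which is the reason for unmasking the diol before the ester is reduced.

Step 4
Reactants: 5 methyl (5S,6R)-5,6-dihydroxycyclohexa-1,3-diene-1-carboxylate
Product: 7 (1S,2R)-3-(hydroxymethyl)cyclohexa-3,5-diene-1,2-diol, via dihydroxy dienal 6 (not isolated)
Conditions: i-Bu2AlH (5 equiv), THF, −78 → −20 °C; then aq. KNaC4H4O6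
Reagents that add atoms: none
Why: Hydride reduction of the dienoate, 1,2-selective with i-Bu2AlH at low temperature, by way of the aluminium hemiacetal and aldehyde 6; the two hydroxyls are only deprotonated, no stereocentre is touched, and the tartrate work-up keeps the acid-labile triol away from acid.

Step 5
Reactants: 7 (1S,2R)-3-(hydroxymethyl)cyclohexa-3,5-diene-1,2-diol
Product: 9 [(5S,6R)-5-(benzoyloxy)-6-hydroxycyclohexa-1,3-dien-1-yl]methyl benzoate, via primary monobenzoate 8 (not isolated)
Conditions: BzCl (2.1 equiv), pyridine, CH2Cl2, −40 °C
Reagents that add atoms: benzoyl chloride, O=C(Cl)c1ccccc1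
Why: Sterically controlled acylation: the primary allylic hydroxyl reacts first (8), then the distal pseudo-equatorial 5-OH, while the 6-OH is flanked by the trisubstituted C1 with its new benzoyloxymethyl group and sits pseudo-axial to avoid allylic 1,2-strain; low temperature and the weak base limit cis-1,2 acyl migration.

Step 6
Reactants: 9 [(5S,6R)-5-(benzoyloxy)-6-hydroxycyclohexa-1,3-dien-1-yl]methyl benzoate
Product: 10 [(1S,2S,3S,6R)-3-(benzoyloxy)-2-hydroxy-7-oxabicyclo[4.1.0]hept-4-en-1-yl]methyl benzoate
Conditions: VO(acac)2 (5 mol %), t-BuOOH (1.5 equiv, in decane), CH2Cl2, 0 °C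
Reagents that add atoms: tert-butyl hydroperoxide, CC(C)(C)OO
Why: Hydroxyl-directed epoxidation: the vanadium alkoxide of the 6-OH delivers the peroxide oxygen to its own face of the adjacent trisubstituted C1=C2 bond of the diene, setting both new stereocentres (target C1 and C6) cis to O2; the other double bond is only homoallylic to the hydroxyl and deactivated by the allylic benzoate, and the neutral conditions spare the vinyl epoxide.

## Compound list

1 | methyl 2-oxo-2H-pyran-3-carboxylate | COC(=O)C1=CC=COC1=O | starting material
2 | 2,2-dimethyl-1,3-dioxole | CC1(C)OC=CO1 | starting material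
3 | methyl (1R,4S,7S,8R)-7,8-(isopropylidenedioxy)-3-oxo-2-oxabicyclo[2.2.2]oct-5-ene-4-carboxylate | COC(=O)[C@@]12C=C[C@@H](OC1=O)[C@@H]3OC(C)(C)O[C@H]23 | intermediate
4 | methyl (3aR,7aS)-2,2-dimethyl-3a,7a-dihydro-1,3-benzodioxole-4-carboxylate | COC(=O)C1=CC=C[C@@H]2OC(C)(C)O[C@H]12 | intermediate
5 | methyl (5S,6R)-5,6-dihydroxycyclohexa-1,3-diene-1-carboxylate | COC(=O)C1=CC=C[C@H](O)[C@@H]1O | intermediate
6 | (5S,6R)-5,6-dihydroxycyclohexa-1,3-diene-1-carbaldehyde | O=CC1=CC=C[C@H](O)[C@@H]1O | intermediate (not isolated)
7 | (1S,2R)-3-(hydroxymethyl)cyclohexa-3,5-diene-1,2-diol | OCC1=CC=C[C@H](O)[C@@H]1O | intermediate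
8 | [(5S,6R)-5,6-dihydroxycyclohexa-1,3-dien-1-yl]methyl benzoate | O=C(OCC1=CC=C[C@H](O)[C@@H]1O)c1ccccc1 | intermediate (not isolated)
9 | [(5S,6R)-5-(benzoyloxy)-6-hydroxycyclohexa-1,3-dien-1-yl]methyl benzoate | O=C(OCC1=CC=C[C@H](OC(=O)c2ccccc2)[C@@H]1O)c1ccccc1 | intermediate
10 | [(1S,2S,3S,6R)-3-(benzoyloxy)-2-hydroxy-7-oxabicyclo[4.1.0]hept-4-en-1-yl]methyl benzoate | O=C(OC[C@@]12O[C@@H]1C=C[C@H](OC(=O)c1ccccc1)[C@@H]2O)c1ccccc1 | target

## Step count and risks

Total steps: 6. Longest linear sequence: 6 (from 1).

**Step 1 (key step).**
- What may go wrong: incomplete facial discrimination or erosion of the endo preference, either of which lowers the enantiomeric purity of 4. Acid-induced oligomerisation of the enol acetal 2 at the copper centre, or an uncatalysed background cycloaddition, are further risks.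
- Fallback (sets out from 1 and 2, comes back at 5):
  - 1 and 2 are heated without catalyst in toluene. The racemic adduct, 3 together with its antipode methyl (1S,4R,7R,8S)-7,8-(isopropylidenedioxy)-3-oxo-2-oxabicyclo[2.2.2]oct-5-ene-4-carboxylate F1, loses CO2 in the same pot to give 4 with methyl (3aS,7aR)-2,2-dimethyl-3a,7a-dihydro-1,3-benzodioxole-4-carboxylate F2.
  - Hydrolysis as in step 3 gives 5 with methyl (5R,6S)-5,6-dihydroxycyclohexa-1,3-diene-1-carboxylate F3.
  - An enzymatic kinetic resolution (Burkholderia cepacia lipase, vinyl acetate, t-BuOMe) is screened to acetylate the unwanted antipode at its less hindered hydroxyl, giving methyl (5R,6S)-5-(acetyloxy)-6-hydroxycyclohexa-1,3-diene-1-carboxylate F4. This is separated from unreacted 5, which enters step 4.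

**Step 3.**
- What may go wrong: acid-catalysed dehydration of the diene diol to a hydroxybenzoate during acetal cleavage.
- Fallback (sets out from 3, comes back at 5): the acetonide is hydrolysed on the bridged lactone, where no diene is present, to give methyl (1R,4S,7R,8R)-7,8-dihydroxy-3-oxo-2-oxabicyclo[2.2.2]oct-5-ene-4-carboxylate F5. CO2 is then extruded thermally under neutral conditions to give 5 directly.

**Step 5.**
- What may go wrong: insufficient discrimination between the two secondary hydroxyls, or benzoyl migration between them.
- Fallback (sets out from 4, comes back at 9):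
  - 4 is reduced with i-Bu2AlH to [(3aR,7aS)-2,2-dimethyl-3a,7a-dihydro-1,3-benzodioxol-4-yl]methanol F6.
  - F6 is benzoylated to [(3aR,7aS)-2,2-dimethyl-3a,7a-dihydro-1,3-benzodioxol-4-yl]methyl benzoate F7.
  - The acetonide is cleaved to give 8, this time isolated.
  - The single remaining acylation is carried out through the stannylene acetal (Bu2SnO, then BzCl), which acylates the pseudo-equatorial distal oxygen, to give 9.

**Step 6.**
- What may go wrong: competing oxidation of the other double bond or of the allylic alcohol to a dienone that aromatises, delivery to the wrong face, or opening of the vinyl epoxide.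
- Fallback (sets out from 7, comes back at 10): the order of the last two steps is inverted. Triol 7, in which both the primary and the ring allylic hydroxyl direct vanadium to the same double bond, is epoxidised to (1S,2S,3S,6R)-1-(hydroxymethyl)-7-oxabicyclo[4.1.0]hept-4-ene-2,3-diol F8. F8 is then dibenzoylated; its 2-OH is now flanked by the quaternary oxirane carbon and is the least accessible of the three, giving 10.

## Further compounds

F1 | step 1 | methyl (1S,4R,7R,8S)-7,8-(isopropylidenedioxy)-3-oxo-2-oxabicyclo[2.2.2]oct-5-ene-4-carboxylate | COC(=O)[C@]12C=C[C@H](OC1=O)[C@H]3OC(C)(C)O[C@@H]23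
F2 | step 1 | methyl (3aS,7aR)-2,2-dimethyl-3a,7a-dihydro-1,3-benzodioxole-4-carboxylate | COC(=O)C1=CC=C[C@H]2OC(C)(C)O[C@@H]12
F3 | step 1 | methyl (5R,6S)-5,6-dihydroxycyclohexa-1,3-diene-1-carboxylate | COC(=O)C1=CC=C[C@@H](O)[C@H]1O
F4 | step 1 | methyl (5R,6S)-5-(acetyloxy)-6-hydroxycyclohexa-1,3-diene-1-carboxylate | COC(=O)C1=CC=C[C@@H](OC(C)=O)[C@H]1O
F5 | step 3 | methyl (1R,4S,7R,8R)-7,8-dihydroxy-3-oxo-2-oxabicyclo[2.2.2]oct-5-ene-4-carboxylate | COC(=O)[C@@]12C=C[C@@H](OC1=O)[C@H](O)[C@@H]2O
F6 | step 5 | [(3aR,7aS)-2,2-dimethyl-3a,7a-dihydro-1,3-benzodioxol-4-yl]methanol | OCC1=CC=C[C@@H]2OC(C)(C)O[C@H]12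
F7 | step 5 | [(3aR,7aS)-2,2-dimethyl-3a,7a-dihydro-1,3-benzodioxol-4-yl]methyl benzoate | O=C(OCC1=CC=C[C@@H]2OC(C)(C)O[C@H]12)c1ccccc1
F8 | step 6 | (1S,2S,3S,6R)-1-(hydroxymethyl)-7-oxabicyclo[4.1.0]hept-4-ene-2,3-diol | OC[C@@]12O[C@@H]1C=C[C@H](O)[C@@H]2O
A1 | alternative 1 | (1S,2S)-3-bromocyclohexa-3,5-diene-1,2-diol | BrC1=CC=C[C@H](O)[C@@H]1O
A2 | alternative 1 | (3aS,7aS)-4-bromo-2,2-dimethyl-3a,7a-dihydro-1,3-benzodioxole | BrC1=CC=C[C@@H]2OC(C)(C)O[C@H]12
A3 | alternative 2 | tert-butyl{[(2Z)-2-[(4R,5S)-5-ethenyl-2,2-dimethyl-1,3-dioxolan-4-yl]penta-2,4-dien-1-yl]oxy}dimethylsilane | C=C[C@@H]1OC(C)(C)O[C@@H]1/C(CO[Si](C)(C)C(C)(C)C)=C\C=C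
A4 | alternative 2 | tert-butyl{[(3aR,7aS)-2,2-dimethyl-3a,7a-dihydro-1,3-benzodioxol-4-yl]methoxy}dimethylsilane | CC(C)(C)[Si](C)(C)OCC1=CC=C[C@@H]2OC(C)(C)O[C@H]12
A5 | alternative 3 | cyclohexa-1,4-dien-1-ylmethanol | OCC1=CCC=CC1
A6 | alternative 3 | [(1R,6R)-7-oxabicyclo[4.1.0]hept-3-en-1-yl]methanol | OC[C@@]12O[C@@H]1CC=CC2
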